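Full conversion of Q is impossible in this flask: Q is used up only through Z, Z also falls into X, and no step leads back from X.

Q 0.30 M; G 1.50 equiv; E 7.9 mol%; volume of the second phase over the first 1.0

    E + G ⇌ Z + D (K1 = 0.072, k1 = 0.87 M⁻¹ s⁻¹)
    Q + Z → J + E (k2 = 3.3 M⁻¹ s⁻¹)
    Z → X (k3 = 0.046 s⁻¹)

* apparent order in G when 30% of the Q are converted (percent change of the rate of making J for one percent more G charged)

1. Write the balance of Q, the limiting reagent. Let kt = 3.3 M⁻¹ s⁻¹ be the constant of Q + Z and kd = 0.046 s⁻¹ that of Z into X. Q falls at kt·[Q]·[Z], and X grows at kd·[Z].
2. Divide the two rates so that [Z] cancels, then integrate. The logarithm of charged Q over present Q equals B times the share of catalyst in X. With 0.0237 M of catalyst charged, the catalyst budget B = kt × catalyst charged / kd = 1.70 is the number of e-folds of Q that one charge can buy. G does not appear in it.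
3. Draw the start. [Z] is zero, so the slope of Q is zero. Reckoned with 0.450 M of G and no D yet, Z rises with time constant 0.701 s towards 27.4% of the catalyst.
4. Draw the knee. D accumulates, and the return of Z + D has constant kr = 12.1 M⁻¹ s⁻¹. At 30% conversion the budget puts 21.0% of the catalyst in X, and D stands near 0.0950 M. Then kr·[D] is larger than kt·[Q], and Z holds 14.1% of the living catalyst.
5. Draw the level. Q runs into 18.3% of its charge, where the budget is spent.
6. Take the order. At fixed conversion, Q, X and D barely move with the charge of G. G left moves by charge over remainder, and the free share of catalyst, one minus the Z share, passes that on. My order is 1.09.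

The forecast gives 1.08, range 1 to 1.16, holding that “catalyst loss to X at fixed conversion is independent of G”.

The flask gives 1.1 at 28.8 s, inside that range. At 40.0 s Q stands at 64.1%, so the budget gives X 26.2%, and the flask reads 26.1%. The passing of Z into X raises the apparent order in E at 30% conversion from 0.98 without it to 1.2, and B holds the catalyst charged but not G. A second flask with twice the G keeps B at 1.70, so at 30% conversion it has 21.0% of the catalyst in X, and it reaches that conversion in 0.573 of the time.

All constants come from no measurement.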